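**Plan**
- Cuts, in retrosynthetic order: the two ester C–O bonds (tiglate on O10, 4-hydroxybenzoate on O6); C9–C10 and C6–C7 of the seven-membered ring; the C4–isopropyl bond; the formyl carbons C6 and C10 are then rejoined as the C=C of a cyclobutene, which is the product of an enone–alkene [2+2] addition.
- Enabling feature: C6 and C10 are both carbinol carbons, sit on the ring-fusion atoms C5 and C1 of the five-membered ring, and are bridged by C7–C8(CH3)=C9. That three-carbon bridge is a 2-methylenepropane-1,3-diyl dianion, so the seven-membered ring is the [4+3] sum of a cis-1,2-diformylcyclopentane and a bis-allyl unit.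
- Forward order: cyclobutane onto 3-methylcyclopentenone; C4 carbinol by isopropyl addition; cyclobutene opened to the dialdehyde; seven-membered ring closed by double allylation; alkene moved to C8=C9 through the C10 ketone; the two esters last.
- Stereochemistry: cis fusion (C1/C5) from the photocycloaddition; absolute configuration from a sulfoximine resolution of the bicyclic ketone; C4 from convex-face addition; C6 from chelation-controlled allylation; C10 from Luche reduction.

Key step: step 7

Remark on numbering: daucane numbering is used (C1 angular C–CH3, C2 and C3 CH2, C4 C(OH)i-Pr, C5 ring-fusion CH, C6 CH–OAr, C7 CH2, C8(CH3)=C9, C10 CH–OTig).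
Remark on the structure: the target SMILES encodes a cis-fused hydroazulene, (1R,4R,5S,6S,10S): H5 and the C1 methyl are syn, the 4-OH lies on the face of the five-membered ring that carries C6 and C10, O6 is syn to H5 and O10 is anti to the C1 methyl. This is the compound made.
Assumption: (S)-N,S-dimethyl-S-phenylsulfoximine, 4-(tert-butyldimethylsilyloxy)benzoic acid and tigloyl chloride are taken as purchasable.

**Route**

Step 1
Reactants: 1 3-methylcyclopent-2-en-1-one; 2 (Z)-1,2-dichloroethene
Product: 3 rac-6,7-dichloro-5-methylbicyclo[3.2.0]heptan-2-one (cis-fused; chlorine epimers)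
Conditions: hν (medium-pressure Hg lamp, Pyrex filter), 2 (10 equiv), CH2Cl2, −20 °C
Reagents that add atoms: (Z)-1,2-dichloroethene 2, Cl/C=C\Cl
Why: The enone–alkene [2+2] photocycloaddition (triplet enone, 1,4-biradical) can only give the cis-fused bicyclo[3.2.0]heptanone, which sets C1 and C5 of the target syn to each other in racemic form, while the chlorine-bearing centres are removed in step 2.

Step 2
Reactants: 3 rac-6,7-dichloro-5-methylbicyclo[3.2.0]heptan-2-one
Product: 4 rac-5-methylbicyclo[3.2.0]hept-6-en-2-one
Conditions: activated Zn dust, EtOH/H2O 4:1, reflux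
Reagents that add atoms: none
Why: Zinc-mediated reductive 1,2-elimination of the vicinal dichloride is an established way to turn dichloroethene photoadducts into cyclobutenes and touches no stereocentre that is kept.

Step 3
Reactants: 4 rac-5-methylbicyclo[3.2.0]hept-6-en-2-one; 5 (S)-N,S-dimethyl-S-phenylsulfoximine
Product: 6 (1R,2S,5S)-5-methyl-2-{[(S)-N-methyl-S-phenylsulfonimidoyl]methyl}bicyclo[3.2.0]hept-6-en-2-ol
Conditions: 5, n-BuLi, THF, −78 °C; then 4, −78 °C; H2O quench; separation of the two diastereomers on silica gel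
Reagents that add atoms: (S)-N,S-dimethyl-S-phenylsulfoximine 5, C[S@@](=O)(=NC)c1ccccc1
Why: In this Johnson sulfoximine resolution the lithiated sulfoximine adds to the convex face of both ketone enantiomers, so the racemate becomes two separable diastereomers, and the one derived from the (1R,5S)-ketone (to be assigned by X-ray analysis) is kept.

Step 4
Reactants: 6 β-hydroxysulfoximine
Product: 7 (1R,5S)-5-methylbicyclo[3.2.0]hept-6-en-2-one
Conditions: toluene, reflux; distillation of 7 from the involatile sulfoximine
Reagents that add atoms: none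
Why: Thermal retro-addition of the β-hydroxysulfoximine, the second half of the Johnson resolution, returns the ketone as a single enantiomer together with the recoverable sulfoximine and leaves C1 and C5 untouched.

Step 5
Reactants: 7 (1R,5S)-5-methylbicyclo[3.2.0]hept-6-en-2-one; 8 isopropylmagnesium chloride
Product: 9 (1R,2R,5S)-5-methyl-2-(propan-2-yl)bicyclo[3.2.0]hept-6-en-2-ol
Conditions: anhydrous CeCl3, THF; 8, −78 °C, 1 h; then 7, −78 → 0 °C; aq. NH4Cl
Reagents that add atoms: isopropylmagnesium chloride 8, CC(C)[Mg]Cl
Why: The Imamoto organocerium addition suppresses enolisation and β-hydride reduction of the hindered ketone, and the nucleophile enters from the convex face of the bicycle (anti to the cyclobutene), which puts the hydroxyl on the face of the four-membered ring and sets C4 of the target.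

Step 6
Reactants: 9 (1R,2R,5S)-5-methyl-2-(propan-2-yl)bicyclo[3.2.0]hept-6-en-2-ol
Product: 11 (1R,2R,3R)-3-hydroxy-1-methyl-3-(propan-2-yl)cyclopentane-1,2-dicarbaldehyde, via secondary ozonide 10 (not isolated)
Conditions: O3, CH2Cl2, −78 °C; then PPh3, −78 °C → rt; used crude at once
Reagents that add atoms: ozone, [O-][O+]=O
Why: Ozonolysis of the strained cyclobutene with reductive work-up (Criegee mechanism) cleaves the ring C=C into the C6 and C10 formyl groups, which remain cis because they were the two ends of that double bond, and the neutral conditions should avoid epimerisation at C5 and loss of the β-hydroxyl.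

Step 7
Reactants: 11 (1R,2R,3R)-3-hydroxy-1-methyl-3-(propan-2-yl)cyclopentane-1,2-dicarbaldehyde; 12 3-bromo-2-(bromomethyl)prop-1-ene
Product: 15 (1R,4R,5S,6S,10S)-8-methylidenedaucane-4,6,10-triol, via bromo alcohol 13 (not isolated), via allylindium 14 (not isolated)
Conditions: In powder (3 equiv), 12 (1.2 equiv, slow addition), THF/H2O 1:1, 0.01 M in 11, rt
Reagents that add atoms: 3-bromo-2-(bromomethyl)prop-1-ene 12, C=C(CBr)CBr
Why: Proposed new method: zerovalent indium inserts into one C–Br bond of 12 and the allylindium adds through its γ-carbon to the C6 formyl group of 11 to give 13, after which the second C–Br bond is metallated to 14 and this adds in the same SE2' sense to the C10 formyl group, so that C6–C7 and C9–C10 form in one flask; the closest known reactions are the aqueous indium Barbier allylation of hydroxy aldehydes and lactols, the double allylation of two aldehyde molecules by this dibromide, and the two-stage [3+4] annulation of 1,4-dicarbonyl compounds with 2-methylenepropane-1,3-diyl reagents. The seven-membered ring closes by a 7-exo-trig addition to the aldehyde, which the cis-1,2 relation of the two formyl groups on the cyclopentane makes possible by holding the tethered allylmetal next to C10, and high dilution keeps this ahead of intermolecular addition. C6 is controlled by a chelate of indium between the C6 carbonyl oxygen and the free C4 hydroxyl: the allyl group enters from the face of H5, anti to the quaternary C1, which is the 6S configuration of the target. C10 is controlled by the ring-closing transition state, which should place the new hydroxyl pseudo-equatorial (10S), but this centre is oxidised in step 9 and an epimer would converge there. The step needs site selectivity of the first, intermolecular addition for the C6 aldehyde, because only then is C6 set under chelate control; this is secured by the C6 formyl group sitting on a tertiary carbon and being activated by the chelate, whereas the C10 formyl group is neopentylic.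

Step 8
Reactants: 15 (1R,4R,5S,6S,10S)-8-methylidenedaucane-4,6,10-triol
Product: 16 (1R,4R,5S,6S,10S)-4,6-O-isopropylidene-8-methylidenedaucane-4,6,10-triol
Conditions: 2,2-dimethoxypropane, pyridinium p-toluenesulfonate (cat.), acetone, rt
Reagents that add atoms: 2,2-dimethoxypropane, COC(C)(C)OC
Why: Acid-catalysed transacetalisation under thermodynamic control forms the six-membered 1,3-dioxane across the C4 and C6 hydroxyls, the only 1,3-diol pair (both other pairs would need seven-membered acetals), and so leaves the C10 hydroxyl as the single free alcohol.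

Step 9
Reactants: 16 (1R,4R,5S,6S,10S)-4,6-O-isopropylidene-8-methylidenedaucane-4,6,10-triol
Product: 18 (1R,4R,5S,6S)-4,6-O-isopropylidene-4,6-dihydroxydauc-8-en-10-one, via β,γ-unsaturated ketone 17 (not isolated)
Conditions: Dess–Martin periodinane, pyridine, CH2Cl2, 0 °C → rt; aq. Na2S2O3/NaHCO3 work-up; then DBU (0.2 equiv), CH2Cl2, rt
Reagents that add atoms: none
Why: Dess–Martin oxidation of the only free secondary alcohol followed by base-mediated isomerisation through the dienolate draws the exocyclic C8 methylene into conjugation with the single carbonyl group at C10, so the alkene can only end at C8=C9, while C5 and C6 are protected from enolate chemistry by the acetal.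

Step 10
Reactants: 18 (1R,4R,5S,6S)-4,6-O-isopropylidene-4,6-dihydroxydauc-8-en-10-one
Product: 19 (1R,4R,5S,6S)-4,6-dihydroxydauc-8-en-10-one
Conditions: AcOH/THF/H2O 3:1:1, 40 °C
Reagents that add atoms: none
Why: Mild acid hydrolysis of the isopropylidene acetal frees the C4/C6 diol, and the enone and the tertiary alcohol should tolerate aqueous acetic acid.

Step 11
Reactants: 19 (1R,4R,5S,6S)-4,6-dihydroxydauc-8-en-10-one; 20 4-(tert-butyldimethylsilyloxy)benzoic acid
Product: 22 (1R,4R,5S,6S)-6-[4-(tert-butyldimethylsilyloxy)benzoyloxy]-4-hydroxydauc-8-en-10-one, via acid chloride 21 (not isolated)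
Conditions: 20, (COCl)2, DMF (cat.), CH2Cl2, 0 °C → rt, evaporate; then 19, pyridine, DMAP, CH2Cl2, 0 °C → rt
Reagents that add atoms: 4-(tert-butyldimethylsilyloxy)benzoic acid 20, CC(C)(C)[Si](C)(C)Oc1ccc(cc1)C(=O)O
Why: DMAP-catalysed acylation by the acid chloride occurs at the secondary C6 hydroxyl only, because the tertiary C4 hydroxyl is inert and C10 is a ketone at this stage, and the ester is introduced after the base isomerisation so that the C6 acyloxy group never meets dienolate-forming conditions.

Step 12
Reactants: 22 (1R,4R,5S,6S)-6-[4-(tert-butyldimethylsilyloxy)benzoyloxy]-4-hydroxydauc-8-en-10-one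
Product: 23 (1R,4R,5S,6S,10S)-6-[4-(tert-butyldimethylsilyloxy)benzoyloxy]dauc-8-ene-4,10-diol
Conditions: NaBH4, CeCl3·7H2O, MeOH, −78 °C
Reagents that add atoms: none
Why: In this Luche 1,2-reduction the preferred conformer of the cis-fused enone has the C1–C2 bond of the five-membered ring pseudo-axial next to the carbonyl group (C1 methyl, C4 and the C6 ester pseudo-equatorial), so hydride should enter anti to that bond on the convex face of H5 and the angular methyl and give the pseudo-equatorial 10S alcohol.

Step 13
Reactants: 23 (1R,4R,5S,6S,10S)-6-[4-(tert-butyldimethylsilyloxy)benzoyloxy]dauc-8-ene-4,10-diol; 24 (E)-2-methylbut-2-enoyl chloride (tigloyl chloride)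
Product: 25 (1R,4R,5S,6S,10S)-6-[4-(tert-butyldimethylsilyloxy)benzoyloxy]-10-[(E)-2-methylbut-2-enoyloxy]dauc-8-en-4-ol
Conditions: 24, pyridine, DMAP (1 equiv), CH2Cl2, rt → 40 °C
Reagents that add atoms: (E)-2-methylbut-2-enoyl chloride 24, C/C=C(\C)C(=O)Cl
Why: DMAP-promoted acylation of the one remaining secondary alcohol proceeds with retention at C10, pyridine rather than a trialkylamine is used so that the acid chloride is not deconjugated through a vinylketene, and the E geometry of the tiglate is the stable one.

Step 14
Reactants: 25 (1R,4R,5S,6S,10S)-6-[4-(tert-butyldimethylsilyloxy)benzoyloxy]-10-[(E)-2-methylbut-2-enoyloxy]dauc-8-en-4-ol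
Product: 26 (1R,4R,5S,6S,10S)-4-hydroxy-6-(4-hydroxybenzoyloxy)-10-[(E)-2-methylbut-2-enoyloxy]dauc-8-ene (target)
Conditions: Bu4NF, AcOH (1:1), THF, 0 °C
Reagents that add atoms: none
Why: Fluoride-mediated desilylation cleaves the aryl silyl ether selectively, and the acetic acid buffer keeps the liberated phenoxide from attacking the two esters.

**Compound list**
1 | 3-methylcyclopent-2-en-1-one | CC1=CC(=O)CC1 | starting material
2 | (Z)-1,2-dichloroethene | Cl/C=C\Cl | starting material
3 | rac-6,7-dichloro-5-methylbicyclo[3.2.0]heptan-2-one, cis-fused, chlorine epimers (racemate; the enantiomer carried on is drawn) | ClC1C(Cl)[C@@H]2[C@@]1(C)CCC2=O | intermediate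
4 | rac-5-methylbicyclo[3.2.0]hept-6-en-2-one (racemate; the enantiomer carried on is drawn) | C1=C[C@@H]2[C@@]1(C)CCC2=O | intermediate
5 | (S)-N,S-dimethyl-S-phenylsulfoximine | C[S@@](=O)(=NC)c1ccccc1 | starting material
6 | (1R,2S,5S)-5-methyl-2-{[(S)-N-methyl-S-phenylsulfonimidoyl]methyl}bicyclo[3.2.0]hept-6-en-2-ol | C1=C[C@@H]2[C@@]1(C)CC[C@@]2(O)C[S@@](=O)(=NC)c1ccccc1 | intermediate
7 | (1R,5S)-5-methylbicyclo[3.2.0]hept-6-en-2-one | C1=C[C@@H]2[C@@]1(C)CCC2=O | intermediate
8 | isopropylmagnesium chloride | CC(C)[Mg]Cl | starting material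
9 | (1R,2R,5S)-5-methyl-2-(propan-2-yl)bicyclo[3.2.0]hept-6-en-2-ol | C1=C[C@@H]2[C@@]1(C)CC[C@@]2(O)C(C)C | intermediate
10 | secondary ozonide of 9 (1,2,4-trioxolane spanning C6 and C10; acetal configurations as formed) | C13OOC(O3)[C@@H]2[C@@]1(C)CC[C@@]2(O)C(C)C | intermediate (not isolated)
11 | (1R,2R,3R)-3-hydroxy-1-methyl-3-(propan-2-yl)cyclopentane-1,2-dicarbaldehyde | O=C[C@]1(C)CC[C@@](O)(C(C)C)[C@@H]1C=O | intermediate
12 | 3-bromo-2-(bromomethyl)prop-1-ene | C=C(CBr)CBr | starting material
13 | (1R,2S,3R)-2-[(1S)-3-(bromomethyl)-1-hydroxybut-3-en-1-yl]-3-hydroxy-1-methyl-3-(propan-2-yl)cyclopentane-1-carbaldehyde | O=C[C@]1(C)CC[C@@](O)(C(C)C)[C@@H]1[C@@H](O)CC(=C)CBr | intermediate (not isolated)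
14 | allylindium dibromide derived from 13 (simplest formulation) | O=C[C@]1(C)CC[C@@](O)(C(C)C)[C@@H]1[C@@H](O)CC(=C)C[In](Br)Br | intermediate (not isolated)
15 | (1R,4R,5S,6S,10S)-8-methylidenedaucane-4,6,10-triol | O[C@H]1CC(=C)C[C@H](O)[C@@H]2[C@@]1(C)CC[C@@]2(O)C(C)C | intermediate
16 | (1R,4R,5S,6S,10S)-4,6-O-isopropylidene-8-methylidenedaucane-4,6,10-triol | O[C@H]1CC(=C)C[C@H](OC(C)(C)O3)[C@@H]2[C@@]1(C)CC[C@@]23C(C)C | intermediate
17 | (1R,4R,5S,6S)-4,6-O-isopropylidene-4,6-dihydroxy-8-methylidenedaucan-10-one | O=C1CC(=C)C[C@H](OC(C)(C)O3)[C@@H]2[C@@]1(C)CC[C@@]23C(C)C | intermediate (not isolated)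
18 | (1R,4R,5S,6S)-4,6-O-isopropylidene-4,6-dihydroxydauc-8-en-10-one | O=C1C=C(C)C[C@H](OC(C)(C)O3)[C@@H]2[C@@]1(C)CC[C@@]23C(C)C | intermediate
19 | (1R,4R,5S,6S)-4,6-dihydroxydauc-8-en-10-one | O=C1C=C(C)C[C@H](O)[C@@H]2[C@@]1(C)CC[C@@]2(O)C(C)C | intermediate
20 | 4-(tert-butyldimethylsilyloxy)benzoic acid | CC(C)(C)[Si](C)(C)Oc1ccc(cc1)C(=O)O | starting material
21 | 4-(tert-butyldimethylsilyloxy)benzoyl chloride | CC(C)(C)[Si](C)(C)Oc1ccc(cc1)C(=O)Cl | intermediate (not isolated)
22 | (1R,4R,5S,6S)-6-[4-(tert-butyldimethylsilyloxy)benzoyloxy]-4-hydroxydauc-8-en-10-one | O=C1C=C(C)C[C@H](OC(=O)c3ccc(O[Si](C)(C)C(C)(C)C)cc3)[C@@H]2[C@@]1(C)CC[C@@]2(O)C(C)C | intermediate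
23 | (1R,4R,5S,6S,10S)-6-[4-(tert-butyldimethylsilyloxy)benzoyloxy]dauc-8-ene-4,10-diol | O[C@H]1C=C(C)C[C@H](OC(=O)c3ccc(O[Si](C)(C)C(C)(C)C)cc3)[C@@H]2[C@@]1(C)CC[C@@]2(O)C(C)C | intermediate
24 | (E)-2-methylbut-2-enoyl chloride (tigloyl chloride) | C/C=C(\C)C(=O)Cl | starting material
25 | (1R,4R,5S,6S,10S)-6-[4-(tert-butyldimethylsilyloxy)benzoyloxy]-10-[(E)-2-methylbut-2-enoyloxy]dauc-8-en-4-ol | C/C=C(\C)C(=O)O[C@H]1C=C(C)C[C@H](OC(=O)c3ccc(O[Si](C)(C)C(C)(C)C)cc3)[C@@H]2[C@@]1(C)CC[C@@]2(O)C(C)C | intermediate
26 | (1R,4R,5S,6S,10S)-4-hydroxy-6-(4-hydroxybenzoyloxy)-10-[(E)-2-methylbut-2-enoyloxy]dauc-8-ene | C/C=C(\C)C(=O)O[C@H]1C=C(C)C[C@H](OC(=O)c2ccc(O)cc2)[C@@H]2[C@@]1(C)CC[C@@]2(O)C(C)C | target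

**Count and risks**
Total step count: 14. Longest linear sequence: 14 steps (1 → 26); every other input is a purchased reagent.

Most likely to fail, first: step 7. After the first addition the pendant allylic bromide may be lost by protonolysis of its indium derivative, by intermolecular addition to a second dialdehyde, or by ether formation with the C6 hydroxyl before it closes onto the hindered C10 carbonyl, which may also be masked as a hemiacetal. The first addition may also lack site or facial selectivity. The fallback sets out from 11 and returns at 19, using only known reactions and closing the ring at C8=C9 instead. Indium-mediated Barbier addition of 3-bromo-2-methylprop-1-ene (1.1 equiv, THF/H2O) to the C6 formyl group, under the same chelate control, should give the hydroxy aldehyde F1 (expected to rest as its five-membered lactol). Excess vinylmagnesium bromide (THF, 0 °C → rt) then adds at C10 to give the diene triol F2 as C10 epimers. Ring-closing metathesis with the second-generation Grubbs catalyst, (H2IMes)(PCy3)Cl2Ru=CHPh, in CH2Cl2 at 40 °C gives the cycloheptene triol F3, and MnO2 in CH2Cl2 oxidises only the allylic C10 alcohol to give 19.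

Second: step 12. Hydride delivery may show poor facial selectivity, or prefer the concave face if the seven-membered ring adopts the other conformer, and then the 10R alcohol results. The fallback sets out from 22 and returns at 25. The reduction is run as before and the 10R alcohol F4 is esterified with tiglic acid under Mitsunobu conditions (PPh3, diisopropyl azodicarboxylate, toluene, 0 °C → rt), so that the ester is installed with inversion at C10 and 25 is reached directly.

Third: step 8. Acetal exchange may stall at mixed acetals of the C10 hydroxyl, or the dioxane on the fully substituted C4 may form incompletely because of 1,3-diaxial strain. The fallback sets out from 15 and returns at 22 without a protecting group, relying on steric differentiation. Acid chloride 21 (1.05 equiv, made from 20 as in step 11; pyridine, DMAP cat., CH2Cl2, −20 °C) should acylate the C6 hydroxyl, which is next to a CH, ahead of the neopentylic C10 hydroxyl to give the C6 mono-ester F5. Dess–Martin oxidation then gives the β,γ-unsaturated ketone F6, and brief treatment with a catalytic amount of DBU at −20 → 0 °C moves the alkene into conjugation to give 22; the exposure is kept short to avoid vinylogous elimination of the C6 ester.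

**Further compounds**
F1 | step 7 | (1R,2S,3R)-3-hydroxy-2-[(1S)-1-hydroxy-3-methylbut-3-en-1-yl]-1-methyl-3-(propan-2-yl)cyclopentane-1-carbaldehyde (open form of the lactol) | O=C[C@]1(C)CC[C@@](O)(C(C)C)[C@@H]1[C@@H](O)CC(C)=C
F2 | step 7 | (1R,2S,3R)-3-hydroxy-2-[(1S)-1-hydroxy-3-methylbut-3-en-1-yl]-1-(1-hydroxyprop-2-en-1-yl)-1-methyl-3-(propan-2-yl)cyclopentane (C10 epimers) | C=CC(O)[C@]1(C)CC[C@@](O)(C(C)C)[C@@H]1[C@@H](O)CC(C)=C
F3 | step 7 | (1R,4R,5S,6S)-dauc-8-ene-4,6,10-triol (C10 epimers) | OC1C=C(C)C[C@H](O)[C@@H]2[C@@]1(C)CC[C@@]2(O)C(C)C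
F4 | step 12 | (1R,4R,5S,6S,10R)-6-[4-(tert-butyldimethylsilyloxy)benzoyloxy]dauc-8-ene-4,10-diol | O[C@@H]1C=C(C)C[C@H](OC(=O)c3ccc(O[Si](C)(C)C(C)(C)C)cc3)[C@@H]2[C@@]1(C)CC[C@@]2(O)C(C)C
F5 | step 8 | (1R,4R,5S,6S,10S)-6-[4-(tert-butyldimethylsilyloxy)benzoyloxy]-8-methylidenedaucane-4,10-diol | O[C@H]1CC(=C)C[C@H](OC(=O)c3ccc(O[Si](C)(C)C(C)(C)C)cc3)[C@@H]2[C@@]1(C)CC[C@@]2(O)C(C)C
F6 | step 8 | (1R,4R,5S,6S)-6-[4-(tert-butyldimethylsilyloxy)benzoyloxy]-4-hydroxy-8-methylidenedaucan-10-one | O=C1CC(=C)C[C@H](OC(=O)c3ccc(O[Si](C)(C)C(C)(C)C)cc3)[C@@H]2[C@@]1(C)CC[C@@]2(O)C(C)C
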